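- Percent of the substrate charged is the unit you read, and in it the closed flask midnight looks just like the alder run: the same vessel, the same c(substrate) of 1.0 M, and alder's last reading falls at midnight's end, 20 min.

| flask | substrate | remark | time |
|---|---|---|---|
| alder | 1 M | run made earlier |  |
| larch | 0.50 M | run made earlier |  |
| oak | 2 M | run made earlier |  |
| dusk | 1.0 M | one stirred flow tank at steady state, fed with the mixture as stated, mean residence time 20 min |  |
| midnight | 1.0 M | a closed flask charged with all of it at once and left for 20 min | 20 min |
| spring | 1.0 M | one stirred flow tank at steady state, fed with the mixture as stated, mean residence time 100 min |  |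

| alder: time / min | alder: product / % | larch: time / min | larch: product / % | oak: time / min | oak: product / % |
|---|---|---|---|---|---|
| 4.00 | 0 | 1.00 | 0 | 1.00 | 0.1 |
| 8.00 | 0.3 | 3.00 | 0.2 | 3.00 | 0 |
| 12.0 | 1.3 | 6.00 | 0 | 6.00 | 0.5 |
| 15.0 | 1.9 | 8.00 | 0.2 | 8.00 | 0.5 |
| 20.0 | 3.9 | 12.0 | 0.6 | 12.0 | 1.1 |

(each reading ± 0.3 percentage points)

- the set-up with the highest amount of product at the outlet or at the end, in percent of the substrate put in ("none" if the first two lie within 2 percentage points) (dusk / midnight / spring / none)
- amount of product at the outlet or at the end, in percent of the substrate put in, dusk
- amount of product at the outlet or at the end, in percent of the substrate put in, midnight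
- amount of product at the outlet or at the end, in percent of the substrate put in, spring

- the stated concentrations are those of everything mixed, before any reaction; amounts are the same in each set-up
- the earlier runs were made in a closed, stirred flask
- a reading or a percentage of product counts all its forms, free or not

- Midnight should end where alder ended, near 3.9% give or take 0.3 percentage points, because the charge and the time match.
- Alder starts slowly, with 0.3% at 8.00 min, 1.3% at 12.0 min and 3.9% at 20.0 min, which is an induction period with product growing about as the square of time.
- So carry T = 101 min, my induction time: the time at which the square law through alder's last reading would reach the whole charge. Alder's early product share, as a fraction of the charge, is then about the square of t/T.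
- Go round once more and put T back into alder at 12.0 min: it gives 1.41% against the reading 1.3%, a gap smaller than the scatter.
- A stirred tank holds ages whose mean square is twice the square of the residence time, so my sum for dusk is 7.84%, higher than the forecast's figure below.
- For spring the same sum gives 196%, more than the charge, since its 100 min stands at T. I commit to no number there, just to spring leading.
- The forecast says 5% for dusk, 3.8% for midnight and 32% for spring, so spring, on the ground that “A tank avoids the induction”.
- The flasks give 4.79% for dusk, 3.71% for midnight and 24.5% for spring, so spring leads.

    substrate → intermediate A (k = 0.0910 min⁻¹)
    intermediate A → intermediate B (k = 0.00280 min⁻¹)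
    intermediate B ⇌ intermediate C (K = 38.0, k = 0.0690 min⁻¹)
    intermediate C → product (k = 0.0610 min⁻¹)
    intermediate B ⇌ intermediate D (K = 0.160, k = 1.00 min⁻¹)
    substrate → intermediate D (k = 0.0220 min⁻¹)
    substrate + product ⇌ idle adduct, settled at all times (K = 1.10 L mol⁻¹)

- The square of t/T gives 3.92% for midnight against 3.71%, and 1.41% for larch at 12.0 min against 1.18% without scatter. But midnight has not come to rest: at 20 min it holds 10.3% substrate and 69.3% intermediate A, more than substrate, intermediate B or intermediate C, and intermediate A has a half-life of 4.1 h by its step to intermediate B alone. At 200 min the square law gives 392%, more than the charge. Left ten times as long, midnight stands at 48.0% product.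

(Readings and results come from a simulation from invented constants.)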